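**Retrosynthetic overview**

1. Target 25 comes from tigloylation of the C8 alcohol of the macrocyclic butenolide 23.
2. 23 comes from one Ni/Cr-mediated operation on the open-chain bromo enoate / epoxy aldehyde 21. The C6–C7 bond closes the ten-membered carbocycle, and the C6 alkoxide lactonizes onto the cis ester to give the butenolide. C6 is set here.
3. 21 comes from Sharpless epoxidation and oxidation of an (E)-allylic alcohol. The (Z)-β-bromo enoate comes from Pd-catalysed bromocarbonylative lactonization of a propargylic alcohol (C12 from CO), followed by methanolysis.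
4. C8 comes from Ru transfer hydrogenation of an ynone. C10 comes from a Cu–bis(oxazoline) aldol of an enyne enolsilane with 2,3-dione 7. Dione 7 comes from alkylation of 3,3-dimethoxybutan-2-one with the prenol-derived bromide 4.
5. Ring order: epoxide first (step 13), then carbocycle and butenolide together (step 15).

Assumption: silylating, acylating and oxidizing agents are treated as unnumbered reagents; late compounds use germacrane numbering (C1 ketone, C4–C5 epoxide, C6 lactone carbinol, C7=C11, C8 ester carbinol, C10 acetoxy carbon, C12 lactone carbonyl, C13 acetoxymethyl); the sense of induction in steps 7, 8 and 13 is taken from the established models for these catalysts.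

**Route**

Step 1
Reactants: 1 3-methylbut-2-en-1-ol (prenol)
Product: 2 tert-butyl[(3-methylbut-2-en-1-yl)oxy]diphenylsilane
Conditions: TBDPSCl, imidazole, CH2Cl2, 25 °C
Reagents that add atoms: tert-butyl(chloro)diphenylsilane, CC(C)(C)[Si](Cl)(c1ccccc1)c1ccccc1
Why: Standard silyl ether formation on a primary allylic alcohol gives an acid-stable protecting group that lasts until step 12; no stereocentre is involved.

Step 2
Reactants: 2 tert-butyl[(3-methylbut-2-en-1-yl)oxy]diphenylsilane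
Product: 3 (E)-4-(tert-butyldiphenylsilyloxy)-2-methylbut-2-en-1-ol
Conditions: SeO2 (0.2 equiv), t-BuOOH, salicylic acid (cat.), CH2Cl2, 25 °C
Reagents that add atoms: tert-butyl hydroperoxide, CC(C)(C)OO
Why: Catalytic SeO2 allylic oxidation (ene reaction, then [2,3]-sigmatropic shift) attacks the methyl group trans to the chain and so gives the (E)-allylic alcohol.

Step 3
Reactants: 3 (E)-4-(tert-butyldiphenylsilyloxy)-2-methylbut-2-en-1-ol
Product: 4 (E)-1-bromo-4-(tert-butyldiphenylsilyloxy)-2-methylbut-2-ene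
Conditions: CBr4, PPh3, CH2Cl2, 0 °C
Reagents that add atoms: tetrabromomethane, BrC(Br)(Br)Br
Why: Appel bromination converts the primary allylic alcohol into the bromide under neutral conditions without allylic transposition or loss of the (E)-geometry.

Step 4
Reactants: 5 3,3-dimethoxybutan-2-one; 4 (E)-1-bromo-4-(tert-butyldiphenylsilyloxy)-2-methylbut-2-ene
Product: 7 (E)-8-(tert-butyldiphenylsilyloxy)-6-methyloct-6-ene-2,3-dione, via keto ketal 6 (not isolated)
Conditions: LiN(i-Pr)2, THF, −78 °C; then 4, −78 → 0 °C; then 2 M HCl, THF, 25 °C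
Reagents that add atoms: water, O
Why: Kinetic enolate alkylation at the only enolizable position of the keto ketal forms the C2–C3 bond by SN2 on the allylic bromide, and acid hydrolysis of the ketal unmasks the 1,2-dione.

Step 5
Reactants: 8 tert-butyldimethyl(prop-2-yn-1-yloxy)silane; 9 N-methoxy-N-methylacetamide
Product: 10 5-(tert-butyldimethylsilyloxy)pent-3-yn-2-one
Conditions: n-BuLi, THF, −78 °C; then 9, −78 → 0 °C
Reagents that add atoms: none
Why: Acylation of the lithium acetylide with a Weinreb amide stops at the ynone because the tetrahedral chelate collapses only on work-up.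

Step 6
Reactants: 10 5-(tert-butyldimethylsilyloxy)pent-3-yn-2-one
Product: 11 5-(tert-butyldimethylsilyloxy)-2-(trimethylsilyloxy)pent-1-en-3-yne
Conditions: LiN(i-Pr)2, Me3SiCl (in situ quench), THF, −78 °C
Reagents that add atoms: chlorotrimethylsilane, C[Si](C)(C)Cl
Why: Kinetic deprotonation of the methyl ketone with in situ silylation gives the silyl enol ether needed as the Mukaiyama aldol donor.

Step 7
Reactants: 7 (E)-8-(tert-butyldiphenylsilyloxy)-6-methyloct-6-ene-2,3-dione; 11 5-(tert-butyldimethylsilyloxy)-2-(trimethylsilyloxy)pent-1-en-3-yne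
Product: 12 (6R,10E)-1-(tert-butyldimethylsilyloxy)-12-(tert-butyldiphenylsilyloxy)-6,10-dimethyl-6-(trimethylsilyloxy)dodec-10-en-2-yne-4,7-dione
Conditions: Cu(OTf)2 (10 mol %), (R,R)-2,2′-isopropylidenebis(4-tert-butyl-2-oxazoline) (11 mol %), CH2Cl2, −78 °C; NaHCO3 work-up (TMS ether kept)
Reagents that add atoms: none
Why: Evans copper–bis(oxazoline) Mukaiyama aldol, in which the dione chelates copper and the enolsilane adds to the less hindered acetyl carbonyl on the face left open by the (R,R)-ligand, sets the C10 tertiary carbinol as (R) and delivers it as its TMS ether by silyl transfer.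

Step 8
Reactants: 12 (6R,10E)-1-(tert-butyldimethylsilyloxy)-12-(tert-butyldiphenylsilyloxy)-6,10-dimethyl-6-(trimethylsilyloxy)dodec-10-en-2-yne-4,7-dione
Product: 13 (4S,6R,10E)-1-(tert-butyldimethylsilyloxy)-12-(tert-butyldiphenylsilyloxy)-4-hydroxy-6,10-dimethyl-6-(trimethylsilyloxy)dodec-10-en-2-yn-7-one
Conditions: Ru[(S,S)-TsNCHPhCHPhNH](p-cymene) (2 mol %), i-PrOH, 25 °C (no base)
Reagents that add atoms: none
Why: Noyori asymmetric transfer hydrogenation reduces the ynone far faster than the hindered α-silyloxy dialkyl ketone, the (S,S)-catalyst gives the (S)-propargylic alcohol at C8, and base-free conditions avoid retro-aldol.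

Step 9
Reactants: 13 (4S,6R,10E)-1-(tert-butyldimethylsilyloxy)-12-(tert-butyldiphenylsilyloxy)-4-hydroxy-6,10-dimethyl-6-(trimethylsilyloxy)dodec-10-en-2-yn-7-one
Product: 15 (4S,6R,10E)-4-(tert-butyldimethylsilyloxy)-12-(tert-butyldiphenylsilyloxy)-1,6-dihydroxy-6,10-dimethyldodec-10-en-2-yn-7-one, via tetrasilyl ether 14 (not isolated)
Conditions: TBSOTf, 2,6-lutidine, CH2Cl2, −78 °C; then MeOH, CSA, 0 °C
Reagents that add atoms: tert-butyldimethylsilyl trifluoromethanesulfonate, CC(C)(C)[Si](C)(C)OS(=O)(=O)C(F)(F)F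
Why: Silylation turns the C8 oxygen into an ether that can neither lactonize nor leave in the following palladium step, and mild acid methanolysis then removes only the primary TBS and tertiary TMS ethers (protection followed by selective deprotection).

Step 10
Reactants: 15 (4S,6R,10E)-4-(tert-butyldimethylsilyloxy)-12-(tert-butyldiphenylsilyloxy)-1,6-dihydroxy-6,10-dimethyldodec-10-en-2-yn-7-one
Product: 17 methyl (2Z,4S,6R,10E)-3-bromo-4-(tert-butyldimethylsilyloxy)-12-(tert-butyldiphenylsilyloxy)-6-hydroxy-2-(hydroxymethyl)-6,10-dimethyl-7-oxododeca-2,10-dienoate, via bromoalkylidene β-lactone 16 (not isolated)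
Conditions: PdBr2 (10 mol %), CuBr2 (3 equiv), CO (1 atm), THF, 25 °C; then MeOH, Et3N, 0 °C
Reagents that add atoms: carbon monoxide, [C-]#[O+]; CuBr2 (bromine source), Br[Cu]Br; methanol, CO
Why: Palladium-catalysed halocarbonylative lactonization of a propargylic alcohol (the bromide counterpart of the known PdCl2/CuCl2 reaction) adds the carbonyl to C11 and bromine to C7 on the same side, fixing the tetrasubstituted alkene with Br cis to C12, and methanolysis of the strained β-lactone gives the methyl ester with a free C13 hydroxyl.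

Step 11
Reactants: 17 methyl (2Z,4S,6R,10E)-3-bromo-4-(tert-butyldimethylsilyloxy)-12-(tert-butyldiphenylsilyloxy)-6-hydroxy-2-(hydroxymethyl)-6,10-dimethyl-7-oxododeca-2,10-dienoate
Product: 18 methyl (2Z,4S,6R,10E)-6-acetoxy-2-(acetoxymethyl)-3-bromo-4-(tert-butyldimethylsilyloxy)-12-(tert-butyldiphenylsilyloxy)-6,10-dimethyl-7-oxododeca-2,10-dienoate
Conditions: Ac2O, Et3N, DMAP (0.2 equiv), CH2Cl2, 25 °C
Reagents that add atoms: acetic anhydride, CC(=O)OC(C)=O
Why: DMAP-catalysed acetylation esterifies both the primary allylic alcohol and the tertiary α-keto alcohol, installing the C13 and C10 acetates of the target.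

Step 12
Reactants: 18 methyl (2Z,4S,6R,10E)-6-acetoxy-2-(acetoxymethyl)-3-bromo-4-(tert-butyldimethylsilyloxy)-12-(tert-butyldiphenylsilyloxy)-6,10-dimethyl-7-oxododeca-2,10-dienoate
Product: 19 methyl (2Z,4S,6R,10E)-6-acetoxy-2-(acetoxymethyl)-3-bromo-4,12-dihydroxy-6,10-dimethyl-7-oxododeca-2,10-dienoate
Conditions: HF·pyridine, pyridine, THF, 0 → 25 °C
Reagents that add atoms: none
Why: Buffered fluoride desilylation removes both silyl ethers without touching the acetates, the methyl ester or the vinyl bromide, and the freed C8 hydroxyl is trans to the ester so it cannot lactonize.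

Step 13
Reactants: 19 methyl (2Z,4S,6R,10E)-6-acetoxy-2-(acetoxymethyl)-3-bromo-4,12-dihydroxy-6,10-dimethyl-7-oxododeca-2,10-dienoate
Product: 20 methyl (2Z,4S,6R)-6-acetoxy-2-(acetoxymethyl)-3-bromo-4-hydroxy-9-[(2R,3R)-3-(hydroxymethyl)-2-methyloxiran-2-yl]-6-methyl-7-oxonon-2-enoate
Conditions: Ti(OiPr)4 (0.3 equiv), D-(−)-diethyl tartrate (0.4 equiv), t-BuOOH, 4 Å molecular sieves, CH2Cl2, −20 °C
Reagents that add atoms: tert-butyl hydroperoxide, CC(C)(C)OO
Why: Sharpless asymmetric epoxidation of the (E)-trisubstituted primary allylic alcohol with the D-tartrate gives the (2R,3R)-epoxy alcohol and so sets C4 and C5, while the electron-poor bromo enoate alkene beside the C8 hydroxyl is inert.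

Step 14
Reactants: 20 methyl (2Z,4S,6R)-6-acetoxy-2-(acetoxymethyl)-3-bromo-4-hydroxy-9-[(2R,3R)-3-(hydroxymethyl)-2-methyloxiran-2-yl]-6-methyl-7-oxonon-2-enoate
Product: 21 methyl (2Z,4S,6R)-6-acetoxy-2-(acetoxymethyl)-3-bromo-9-[(2R,3S)-3-formyl-2-methyloxiran-2-yl]-4-hydroxy-6-methyl-7-oxonon-2-enoate
Conditions: TEMPO (0.1 equiv), PhI(OAc)2, CH2Cl2, 25 °C
Reagents that add atoms: none
Why: The oxoammonium (TEMPO) oxidation is selective for the primary alcohol over the hindered secondary C8 alcohol and gives the epoxy aldehyde under neutral conditions without epimerization.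

Step 15
Reactants: 21 methyl (2Z,4S,6R)-6-acetoxy-2-(acetoxymethyl)-3-bromo-9-[(2R,3S)-3-formyl-2-methyloxiran-2-yl]-4-hydroxy-6-methyl-7-oxonon-2-enoate
Product: 23 (4R,5R,6S,8S,10R)-10,13-diacetoxy-4,5-epoxy-8-hydroxy-1-oxogermacr-7(11)-en-12,6-olide, via open hydroxy ester 22 (not isolated)
Conditions: CrCl2 (12 equiv), NiCl2 (0.2 equiv), degassed DMSO/THF, 25 °C, 0.003 M (syringe-pump addition of 21)
Reagents that add atoms: none
Why: In this Nozaki–Hiyama–Kishi reaction nickel inserts into the ester-activated C7–Br bond and transmetalation gives a vinylchromium that adds to the epoxy aldehyde through a chelated macrocyclic transition state (5,6-syn, the sense seen in chromium-mediated closures onto trans-2,3-epoxy aldehydes in the parthenolide series), setting C6 as (S), after which the chromium alkoxide held cis to the ester lactonizes, so the ten-membered carbocycle and the butenolide form in the same flask.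

Step 16
Reactants: 23 (4R,5R,6S,8S,10R)-10,13-diacetoxy-4,5-epoxy-8-hydroxy-1-oxogermacr-7(11)-en-12,6-olide; 24 (E)-2-methylbut-2-enoyl chloride (tigloyl chloride)
Product: 25 (4R,5R,6S,8S,10R)-10,13-diacetoxy-4,5-epoxy-8-[(E)-2-methylbut-2-enoyloxy]-1-oxogermacr-7(11)-en-12,6-olide (CNP0175424.1)
Conditions: pyridine, DMAP (0.1 equiv), CH2Cl2, 0 → 25 °C
Reagents that add atoms: none
Why: DMAP-catalysed esterification of the secondary C8 alcohol with the acid chloride proceeds with retention at C8 and without isomerizing the thermodynamically preferred (E)-tiglate, giving the target.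

**Compound list**

1 | 3-methylbut-2-en-1-ol (prenol) | CC(C)=CCO | starting material
2 | tert-butyl[(3-methylbut-2-en-1-yl)oxy]diphenylsilane | CC(C)=CCO[Si](c1ccccc1)(c1ccccc1)C(C)(C)C | intermediate
3 | (E)-4-(tert-butyldiphenylsilyloxy)-2-methylbut-2-en-1-ol | OC/C(C)=C/CO[Si](c1ccccc1)(c1ccccc1)C(C)(C)C | intermediate
4 | (E)-1-bromo-4-(tert-butyldiphenylsilyloxy)-2-methylbut-2-ene | BrC/C(C)=C/CO[Si](c1ccccc1)(c1ccccc1)C(C)(C)C | intermediate
5 | 3,3-dimethoxybutan-2-one | CC(=O)C(C)(OC)OC | starting material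
6 | (E)-8-(tert-butyldiphenylsilyloxy)-2,2-dimethoxy-6-methyloct-6-en-3-one (not isolated) | COC(C)(OC)C(=O)CC/C(C)=C/CO[Si](c1ccccc1)(c1ccccc1)C(C)(C)C | intermediate
7 | (E)-8-(tert-butyldiphenylsilyloxy)-6-methyloct-6-ene-2,3-dione | CC(=O)C(=O)CC/C(C)=C/CO[Si](c1ccccc1)(c1ccccc1)C(C)(C)C | intermediate
8 | tert-butyldimethyl(prop-2-yn-1-yloxy)silane | C#CCO[Si](C)(C)C(C)(C)C | starting material
9 | N-methoxy-N-methylacetamide | CC(=O)N(C)OC | starting material
10 | 5-(tert-butyldimethylsilyloxy)pent-3-yn-2-one | CC(=O)C#CCO[Si](C)(C)C(C)(C)C | intermediate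
11 | 5-(tert-butyldimethylsilyloxy)-2-(trimethylsilyloxy)pent-1-en-3-yne | C=C(O[Si](C)(C)C)C#CCO[Si](C)(C)C(C)(C)C | intermediate
12 | (6R,10E)-1-(tert-butyldimethylsilyloxy)-12-(tert-butyldiphenylsilyloxy)-6,10-dimethyl-6-(trimethylsilyloxy)dodec-10-en-2-yne-4,7-dione | CC(C)(C)[Si](C)(C)OCC#CC(=O)C[C@@](C)(O[Si](C)(C)C)C(=O)CC/C(C)=C/CO[Si](c1ccccc1)(c1ccccc1)C(C)(C)C | intermediate
13 | (4S,6R,10E)-1-(tert-butyldimethylsilyloxy)-12-(tert-butyldiphenylsilyloxy)-4-hydroxy-6,10-dimethyl-6-(trimethylsilyloxy)dodec-10-en-2-yn-7-one | CC(C)(C)[Si](C)(C)OCC#C[C@@H](O)C[C@@](C)(O[Si](C)(C)C)C(=O)CC/C(C)=C/CO[Si](c1ccccc1)(c1ccccc1)C(C)(C)C | intermediate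
14 | (4S,6R,10E)-1,4-bis(tert-butyldimethylsilyloxy)-12-(tert-butyldiphenylsilyloxy)-6,10-dimethyl-6-(trimethylsilyloxy)dodec-10-en-2-yn-7-one (not isolated) | CC(C)(C)[Si](C)(C)OCC#C[C@@H](O[Si](C)(C)C(C)(C)C)C[C@@](C)(O[Si](C)(C)C)C(=O)CC/C(C)=C/CO[Si](c1ccccc1)(c1ccccc1)C(C)(C)C | intermediate
15 | (4S,6R,10E)-4-(tert-butyldimethylsilyloxy)-12-(tert-butyldiphenylsilyloxy)-1,6-dihydroxy-6,10-dimethyldodec-10-en-2-yn-7-one | OCC#C[C@@H](O[Si](C)(C)C(C)(C)C)C[C@@](C)(O)C(=O)CC/C(C)=C/CO[Si](c1ccccc1)(c1ccccc1)C(C)(C)C | intermediate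
16 | (Z)-3-[(2S,4R,8E)-1-bromo-2-(tert-butyldimethylsilyloxy)-10-(tert-butyldiphenylsilyloxy)-4-hydroxy-4,8-dimethyl-5-oxodec-8-en-1-ylidene]oxetan-2-one (not isolated) | O=C1OC/C1=C(/Br)[C@@H](O[Si](C)(C)C(C)(C)C)C[C@@](C)(O)C(=O)CC/C(C)=C/CO[Si](c1ccccc1)(c1ccccc1)C(C)(C)C | intermediate
17 | methyl (2Z,4S,6R,10E)-3-bromo-4-(tert-butyldimethylsilyloxy)-12-(tert-butyldiphenylsilyloxy)-6-hydroxy-2-(hydroxymethyl)-6,10-dimethyl-7-oxododeca-2,10-dienoate | COC(=O)/C(CO)=C(\Br)[C@@H](O[Si](C)(C)C(C)(C)C)C[C@@](C)(O)C(=O)CC/C(C)=C/CO[Si](c1ccccc1)(c1ccccc1)C(C)(C)C | intermediate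
18 | methyl (2Z,4S,6R,10E)-6-acetoxy-2-(acetoxymethyl)-3-bromo-4-(tert-butyldimethylsilyloxy)-12-(tert-butyldiphenylsilyloxy)-6,10-dimethyl-7-oxododeca-2,10-dienoate | COC(=O)/C(COC(C)=O)=C(\Br)[C@@H](O[Si](C)(C)C(C)(C)C)C[C@@](C)(OC(C)=O)C(=O)CC/C(C)=C/CO[Si](c1ccccc1)(c1ccccc1)C(C)(C)C | intermediate
19 | methyl (2Z,4S,6R,10E)-6-acetoxy-2-(acetoxymethyl)-3-bromo-4,12-dihydroxy-6,10-dimethyl-7-oxododeca-2,10-dienoate | COC(=O)/C(COC(C)=O)=C(\Br)[C@@H](O)C[C@@](C)(OC(C)=O)C(=O)CC/C(C)=C/CO | intermediate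
20 | methyl (2Z,4S,6R)-6-acetoxy-2-(acetoxymethyl)-3-bromo-4-hydroxy-9-[(2R,3R)-3-(hydroxymethyl)-2-methyloxiran-2-yl]-6-methyl-7-oxonon-2-enoate | COC(=O)/C(COC(C)=O)=C(\Br)[C@@H](O)C[C@@](C)(OC(C)=O)C(=O)CC[C@@]1(C)O[C@@H]1CO | intermediate
21 | methyl (2Z,4S,6R)-6-acetoxy-2-(acetoxymethyl)-3-bromo-9-[(2R,3S)-3-formyl-2-methyloxiran-2-yl]-4-hydroxy-6-methyl-7-oxonon-2-enoate | COC(=O)/C(COC(C)=O)=C(\Br)[C@@H](O)C[C@@](C)(OC(C)=O)C(=O)CC[C@@]1(C)O[C@@H]1C=O | intermediate
22 | methyl 3-acetoxy-2-[(4R,5R,6S,8S,10R)-10-acetoxy-4,5-epoxy-6,8-dihydroxy-1-oxogermacran-7-ylidene]propanoate, ester carbonyl cis to C6 (chromium alkoxide in the flask, not isolated) | COC(=O)/C(COC(C)=O)=C1/[C@@H](O)C[C@@](C)(OC(C)=O)C(=O)CC[C@@]2(C)O[C@@H]2[C@H]1O | intermediate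
23 | (4R,5R,6S,8S,10R)-10,13-diacetoxy-4,5-epoxy-8-hydroxy-1-oxogermacr-7(11)-en-12,6-olide | O[C@H]1C[C@@](C)(OC(C)=O)C(=O)CC[C@@]2(C)O[C@@H]2[C@H]2OC(=O)C(COC(C)=O)=C12 | intermediate
24 | (E)-2-methylbut-2-enoyl chloride (tigloyl chloride) | C/C=C(\C)C(Cl)=O | starting material
25 | (4R,5R,6S,8S,10R)-10,13-diacetoxy-4,5-epoxy-8-[(E)-2-methylbut-2-enoyloxy]-1-oxogermacr-7(11)-en-12,6-olide | C/C=C(\C)C(=O)O[C@H]1C[C@@](C)(OC(C)=O)C(=O)CC[C@@]2(C)O[C@@H]2[C@H]2OC(=O)C(COC(C)=O)=C12 | target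

**Step count**

Total steps: 16. Longest linear sequence: 14 (steps 1–4 and 7–16, from prenol); steps 5–6 form the side branch.

**Three steps most likely to fail**

Step 15 (ring closure and lactonization). A tetrasubstituted vinylchromium has to close a strained ten-membered ring. Protodebromination, dimerization, or the Felkin-type (5,6-anti) C6 epimer could win instead. The fallback sets out from diol 19. MnO2 in CH2Cl2 oxidizes only the primary allylic alcohol to the enal methyl (2Z,4S,6R,10E)-6-acetoxy-2-(acetoxymethyl)-3-bromo-4-hydroxy-6,10-dimethyl-7,12-dioxododeca-2,10-dienoate F1. The same CrCl2/NiCl2 closure is then run on the enal, where there is no epoxide to bias the aldehyde face or to meet divalent chromium, so C6 is set by the macrocycle alone. This gives (4E,8S,10R)-10,13-diacetoxy-8-hydroxy-1-oxogermacra-4,7(11)-dien-12,6-olide F2, with C6 arranged in space as in 23. m-CPBA (NaHCO3, CH2Cl2, 0 °C) then epoxidizes the only electron-rich alkene from the outer face of the ring and returns to the route at 23.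

Step 10 (bromocarbonylative lactonization). The precedent is for chlorides and more substituted propargylic alcohols. CuBr2 may brominate the alkene or the ketone, and the primary alcohol may lactonize slowly. The fallback sets out from tetrasilyl ether 14, isolated after the silylation half of step 9. The zerovalent nickel complex Ni(cod)2 (1 equiv) with DBU under CO2 (1 atm, THF, 0 °C) couples alkyne and CO2 to an oxanickelacyclopentenone with the carboxylate on the less hindered C11. NBS cleaves the C7–Ni bond with retention to give (2Z,4S,6R,10E)-3-bromo-4-(tert-butyldimethylsilyloxy)-2-[(tert-butyldimethylsilyloxy)methyl]-12-(tert-butyldiphenylsilyloxy)-6,10-dimethyl-7-oxo-6-(trimethylsilyloxy)dodeca-2,10-dienoic acid F3. Me3SiCHN2 in MeOH/toluene gives its methyl ester F4. CSA in MeOH at 0 °C removes the primary TBS and the TMS ether and returns to the route at 17.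

Step 7 (aldol with the enyne enolsilane). This donor has not been used with 1,2-diones, so regio- and enantioselectivity are by analogy only, and the ynone product may react further. The fallback sets out from dione 7. The same copper catalyst is used with the thioester-derived donor 1-(ethylthio)-1-(trimethylsilyloxy)ethene F5, made from S-ethyl thioacetate with LiN(i-Pr)2 and Me3SiCl. This gives S-ethyl (3R,7E)-9-(tert-butyldiphenylsilyloxy)-3,7-dimethyl-4-oxo-3-(trimethylsilyloxy)non-7-enethioate F6. Palladium-catalysed thioester–alkyne coupling with alkyne 8 (PdCl2(dppf), tri(2-furyl)phosphine, CuI, Et3N, DMF, 50 °C) builds the ynone and returns to the route at 12.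

Further compounds

F1 | step 15 | methyl (2Z,4S,6R,10E)-6-acetoxy-2-(acetoxymethyl)-3-bromo-4-hydroxy-6,10-dimethyl-7,12-dioxododeca-2,10-dienoate | COC(=O)/C(COC(C)=O)=C(\Br)[C@@H](O)C[C@@](C)(OC(C)=O)C(=O)CC/C(C)=C/C=O
F2 | step 15 | (4E,8S,10R)-10,13-diacetoxy-8-hydroxy-1-oxogermacra-4,7(11)-dien-12,6-olide, C6 arranged as in 23 | O[C@H]1C[C@@](C)(OC(C)=O)C(=O)CC/C(C)=C/[C@H]2OC(=O)C(COC(C)=O)=C12
F3 | step 10 | (2Z,4S,6R,10E)-3-bromo-4-(tert-butyldimethylsilyloxy)-2-[(tert-butyldimethylsilyloxy)methyl]-12-(tert-butyldiphenylsilyloxy)-6,10-dimethyl-7-oxo-6-(trimethylsilyloxy)dodeca-2,10-dienoic acid | OC(=O)/C(CO[Si](C)(C)C(C)(C)C)=C(\Br)[C@@H](O[Si](C)(C)C(C)(C)C)C[C@@](C)(O[Si](C)(C)C)C(=O)CC/C(C)=C/CO[Si](c1ccccc1)(c1ccccc1)C(C)(C)C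
F4 | step 10 | methyl (2Z,4S,6R,10E)-3-bromo-4-(tert-butyldimethylsilyloxy)-2-[(tert-butyldimethylsilyloxy)methyl]-12-(tert-butyldiphenylsilyloxy)-6,10-dimethyl-7-oxo-6-(trimethylsilyloxy)dodeca-2,10-dienoate | COC(=O)/C(CO[Si](C)(C)C(C)(C)C)=C(\Br)[C@@H](O[Si](C)(C)C(C)(C)C)C[C@@](C)(O[Si](C)(C)C)C(=O)CC/C(C)=C/CO[Si](c1ccccc1)(c1ccccc1)C(C)(C)C
F5 | step 7 | 1-(ethylthio)-1-(trimethylsilyloxy)ethene | C=C(O[Si](C)(C)C)SCC
F6 | step 7 | S-ethyl (3R,7E)-9-(tert-butyldiphenylsilyloxy)-3,7-dimethyl-4-oxo-3-(trimethylsilyloxy)non-7-enethioate | CCSC(=O)C[C@@](C)(O[Si](C)(C)C)C(=O)CC/C(C)=C/CO[Si](c1ccccc1)(c1ccccc1)C(C)(C)C
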